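An easy step to read is the loss of substrate, so the flask is built up from that step, one process at a time.

| setting | west | grey | blue |
|---|---|---|---|
| substrate | 18 mM | 18 mM | 18 mM |
| first nucleophile | 9.9 mM | 19.8 mM | 19.8 mM |
| second nucleophile | 19.8 mM | 19.8 mM | 19.8 mM |
| protic impurity | 18 mM | 18.0 mM | 18.0 mM |
| temperature | 40 °C | 40 °C | 60 °C |
| remark | run made earlier |  |  |
| time |  | 8.0 min | 8.0 min |

west run (percent of the substrate charged)

| time / min | other capture product / % | solvolysis product / % | target / % | substrate / % |
|---|---|---|---|---|
| 0.200 | 2.8 | 0 | 0.2 | 95.9 |
| 0.333 | 6.1 | 0 | 0.1 | 93.2 |
| 0.667 | 11.1 | 1.4 | 0.4 | 87.5 |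
| 1.33 | 20.3 | 0.9 | 2.1 | 76.4 |
| 2.50 | 34.4 | 2.3 | 2.0 | 60.9 |

(readings scatter by 0.5 percentage points)

- the numbers in the tables scatter with a standard deviation of 0.5 percentage points
- the earlier runs do not show what temperature does; that part of a forecast is a guess
- a reading or a percentage of target counts all its forms, free or not

* which of these there is most of at the end, counted by the substrate in it, grey (substrate / solvolysis product / target / other capture product)
* which of these there is most of at the end, counted by the substrate in it, blue (substrate / solvolysis product / target / other capture product)
* the largest of these amounts at the end, in percent of the substrate charged, grey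
* the largest of these amounts at the end, in percent of the substrate charged, blue

With the main step by itself, west falls to 60.9% of its substrate in 2.50 min, which as a first-order loss means 0.198 min⁻¹. Grey has the same temperature and is given the same constant, so 79.5% of its substrate has reacted after 8.0 min, and that is the first figure for other capture product.

Next comes solvolysis, taken as independent of the second nucleophile, while capture is taken as proportional to it. The ratio of solvolysis product to other capture product at the last west reading, multiplied by the mean second nucleophile of that stretch, 16.7 mM, gives 1.12 mM: the parity amount, the amount of second nucleophile at which solvolysis and capture run equally fast. It rests on a reading of 2.3% with a scatter of 0.5 percentage points. Replacing the curve by its straight mean costs little in west, since the logarithmic mean is 16.5 mM. In grey the mean, with the reacted substrate counted as taking up second nucleophile, is 12.6 mM, and the reckoned figure for other capture product drops to 73.0%.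

Last comes target. Taking the first nucleophile at its charge in west and in grey, although the protic impurity may consume some, the west readings give a selectivity factor of 0.0981 for first over second nucleophile. The reckoned figure for other capture product in grey then drops to 64.0%. For blue, with conversion taken as complete and the parity amount and selectivity factor guessed unchanged at 60 °C, the same reckoning gives 77.9%.

The forecast names other capture product for grey at 66% and other capture product for blue at 82%, a higher blue figure than the reckoning here, and it says of blue: “I guess the rate rises about fivefold”.

Grey ends with other capture product at 65.2%, and blue with other capture product at 68.1%, 14 points under the forecast, with solvolysis product at 18.0%. Blue's own ratio, with a mean second nucleophile of 13.7 mM, gives a parity amount of 3.61 mM at 60 °C, higher than the 1.12 mM read from west at 40 °C.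

    substrate → intermediate (k = 0.200 min⁻¹, Ea = 86.0 kJ mol⁻¹)
    first nucleophile + intermediate → target (k = 222 M⁻¹ min⁻¹, Ea = 50.0 kJ mol⁻¹)
    second nucleophile + intermediate → other capture product (k = 1740 M⁻¹ min⁻¹, Ea = 38.0 kJ mol⁻¹)
    intermediate → solvolysis product (k = 1.72 min⁻¹, Ea = 91.0 kJ mol⁻¹)
    first nucleophile + protic impurity → quenched reagent (k = 4.58 M⁻¹ min⁻¹, Ea = 52.0 kJ mol⁻¹)
    crystals ⇌ target, rate k6*(cs6 - [target]) while solid is left; crystals form when [target] > cs6 (solubility = 17.0 mM, k = 4.14 min⁻¹)
    (constants at 40 °C)

A neighbour flask is blue with 5.0 mM of second nucleophile in place of its charge, the other charges and the time held. Taking that amount as falling from its charge to nil, its mean is 2.50 mM, so the parity amount of 3.61 mM predicts 1.44 of solvolysis product per unit of other capture product. The neighbour gives 44.3% against 25.2%, a ratio of 1.76, higher than the straight mean predicted.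

The readings were computed for an exercise; scatter was added.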